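Watch how much of each substrate has gone, not the clock.

common to all: free catalyst 40 mM
- green: left-handed substrate 1.1 M; right-handed substrate 1.1 M; coupling partner 0.96 M (fed, over 80 min); run made earlier; the fed solution adds 1.0 times the starting volume
- amber: left-handed substrate 1.8 M; right-handed substrate 1.8 M; coupling partner 0.96 M (fed, over 80 min); run made earlier; the fed solution adds 1.0 times the starting volume
- flask: left-handed substrate 0.80 M; right-handed substrate 0.80 M; coupling partner 0.960 M (fed, over 80 min); the fed solution adds 1.0 times the starting volume; time 3.0 d

| run | time / d | left-handed product / % | right-handed product / % |
|---|---|---|---|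
| green | 0.333 | 2.0 | 8.9 |
| green | 0.833 | 3.9 | 15.8 |
| green | 1.67 | 5.6 | 20.4 |
| green | 2.50 | 7.1 | 23.2 |
| green | 4.00 | 7.6 | 25.8 |
| amber | 0.333 | 1.0 | 5.8 |
| amber | 0.833 | 3.0 | 11.0 |
| amber | 1.67 | 3.9 | 15.0 |
| amber | 2.50 | 4.5 | 17.0 |
| amber | 4.00 | 5.2 | 18.6 |

(standard deviation of a reading: 0.3 percentage points)

- free catalyst is single-handed; left-handed substrate and right-handed substrate are mirror images of each other, charged as a racemate, each of them at the stated concentration
- amounts are per litre of the starting volume; all of the dose is in the solution fed
- the numbers in the tables scatter with a standard deviation of 0.3 percentage points
- steps thought possible: free catalyst + left-handed substrate <-> catalyst intermediate A; free catalyst + right-handed substrate <-> catalyst intermediate B; coupling partner + catalyst intermediate A -> free catalyst + left-handed product; coupling partner + catalyst intermediate B -> free catalyst + right-handed product; coupling partner + free catalyst -> spent catalyst A; 2 free catalyst -> spent catalyst B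
- an excess is the difference of the two amounts in percent of their sum
- an excess is below zero if the other one leads

* excess of left-handed product over right-handed product in the product at 4.0 h
* excess of left-handed product over right-handed product in the product at 3.0 d
* part of the left-handed substrate and right-handed substrate charged together that has reacted at 3.0 d

I took the given numbers in turn and asked what each could shift. The feed ended sooner than the first reading at 0.333 d, so I gave its timing little weight. The catalyst charge matched both earlier runs. At 4.00 d the green run had reacted 33.4% with excess −54.5%, the amber run 23.8% with −56.3%, and these two runs differed in substrate charge as well as in conversion.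

The opening lead of the right-handed product is (s − 1)/(s + 1), where s is the rate ratio at equal substrate. Setting s at 4 gives 60.0% and at 5 gives 66.7%, a wider gap than the one between those two readings. So this was the number to know well.

Each substrate being half of what the percentages count, the green run at 4.00 d read 4.40 for the selectivity factor, the logarithm of the share of right-handed substrate left over the logarithm of the share of left-handed substrate left. The amber run read 4.24. My opening excess was therefore −63.0%.

The forecast gave, in the order asked, −62%, −53% and 37%, calling its factor “constant, as expected for competition”.

The flask gave, in the same order, −60.0%, −53.4% and 34.7%.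

    free catalyst + left-handed substrate ⇌ catalyst intermediate A (K = 0.470 M⁻¹, k = 5.20 M⁻¹ min⁻¹)
    free catalyst + right-handed substrate ⇌ catalyst intermediate B (K = 24.0 M⁻¹, k = 6.10 M⁻¹ min⁻¹)
    coupling partner + catalyst intermediate A → free catalyst + left-handed product (k = 0.360 M⁻¹ min⁻¹)
    coupling partner + catalyst intermediate B → free catalyst + right-handed product (k = 0.0320 M⁻¹ min⁻¹)
    coupling partner + free catalyst → spent catalyst A (k = 0.0150 M⁻¹ min⁻¹)
    2 free catalyst → spent catalyst B (k = 0.380 M⁻¹ min⁻¹)

The undoing of catalyst intermediate A is the main reason the right-handed product led: the run without that step ended with an excess of 71.9%, against −53.4%. In the flask, left-handed product at 8.07% and the factor 4.40 gave right-handed product 27.0%, and the flask held 26.5%. In the neighbour charged with 0.24 M of coupling partner, left-handed product at 2.48% gave 10.0%, and that flask held 9.94%.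

The earlier runs and the new flask stem from a simulated flask with constants of no real substance.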